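**Plan**
1. Chain numbering follows heptan-3-one: C1 carries the guaiacyl ring, C7 the syringyl ring. Retrosynthesis: remove the two benzyl ethers, then re-close the β-hydroxy ketone C3(=O)–C4H2–C5H(OH) to a 4,5-dihydro-1,2-oxazole by restoring its N–O and C=N bonds.
2. Enabling feature: the 1,3-relation of the C3 carbonyl and the C5 carbinol is the retron of this five-membered ring (C3=N–O–C5–C4). Its C3–C4 and O–C5 bonds are cut together in a (3+2) sense, after a temporary C6 hydroxyl has been put back as director.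
3. This gives a nitrile oxide (C1–C3, guaiacyl half) and a terminal allylic alcohol (C4–C7, syringyl half).
4. Forward: guaiacyl ester to aldoxime; syringyl bromide plus (S)-epichlorohydrin to chlorohydrin to allylic alcohol; magnesium-alkoxide-directed cycloaddition joins the halves and forms the only new ring; C6–OH is removed; the ring is opened to the aldol; the benzyl groups are removed.
5. Stereochemistry: C5 (R in the target) is set in the cycloaddition by 1,2-relay from the temporary (S)-C6 carbinol, which comes from (S)-epichlorohydrin and is erased afterwards.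

Key step: step 7

Assumption: compounds 1, 5 and 7 are taken as commercial. Both phenols are carried as benzyl ethers, because hypochlorite, the magnesium alkoxide medium and the tin hydride step do not tolerate free, easily oxidised phenols.

**Step 1**
Reactants: 1 methyl 3-(4-hydroxy-3-methoxyphenyl)propanoate
Product: 2 methyl 3-[4-(benzyloxy)-3-methoxyphenyl]propanoate
Conditions: BnBr, K2CO3, acetone, reflux
Reagents that add atoms: benzyl bromide, BrCc1ccccc1
Why: Williamson ether synthesis on the phenoxide masks the phenol, and the ester is left alone by K2CO3.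

**Step 2**
Reactants: 2 methyl 3-[4-(benzyloxy)-3-methoxyphenyl]propanoate
Product: 3 3-[4-(benzyloxy)-3-methoxyphenyl]propanal
Conditions: i-Bu2AlH (1.05 equiv), CH2Cl2, −78 °C; then MeOH, aq. KNaC4H4O6
Reagents that add atoms: none
Why: Partial ester reduction with i-Bu2AlH should stop at the aldehyde, because the aluminium hemiacetal is stable at −78 °C and collapses only on work-up.

**Step 3**
Reactants: 3 3-[4-(benzyloxy)-3-methoxyphenyl]propanal
Product: 4 3-[4-(benzyloxy)-3-methoxyphenyl]propanal oxime (E/Z mixture)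
Conditions: NH2OH·HCl, NaOAc, EtOH/H2O, rt
Reagents that add atoms: hydroxylamine hydrochloride, NO.Cl
Why: Oxime condensation of an unhindered aliphatic aldehyde under buffered conditions; either oxime geometry serves, since it is lost in the nitrile oxide.

**Step 4**
Reactants: 5 4-bromo-2,6-dimethoxyphenol
Product: 6 2-(benzyloxy)-5-bromo-1,3-dimethoxybenzene
Conditions: BnBr, K2CO3, DMF, 60 °C
Reagents that add atoms: benzyl bromide, BrCc1ccccc1
Why: Williamson ether synthesis; DMF and mild heating should overcome the flanking of the phenol by two methoxy groups.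

**Step 5**
Reactants: 6 2-(benzyloxy)-5-bromo-1,3-dimethoxybenzene; 7 (2S)-2-(chloromethyl)oxirane, (S)-epichlorohydrin
Product: 9 (2S)-1-[4-(benzyloxy)-3,5-dimethoxyphenyl]-3-chloropropan-2-ol, via arylmagnesium bromide 8 (not isolated)
Conditions: Mg, I2 (cat.), THF, reflux; then 7, CuI (10 mol %), THF, −40 to 0 °C
Reagents that add atoms: none
Why: Copper-catalysed Grignard opening of the epoxide at its unsubstituted carbon is faster than chloride displacement, and the stereocenter of 7 is not touched, so its configuration is carried into 9.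

**Step 6**
Reactants: 9 (2S)-1-[4-(benzyloxy)-3,5-dimethoxyphenyl]-3-chloropropan-2-ol
Product: 11 (2S)-1-[4-(benzyloxy)-3,5-dimethoxyphenyl]but-3-en-2-ol, via epoxide 10 (not isolated)
Conditions: Me3SI (4 equiv), n-BuLi (3.8 equiv), THF, −20 °C to rt
Reagents that add atoms: trimethylsulfonium iodide, C[S+](C)C.[I-]
Why: Dimethylsulfonium methylide closes the chlorohydrin to epoxide 10, opens it at the terminal carbon, and the γ-oxido sulfonium salt loses Me2S by ylide-mediated elimination (one-carbon epoxide-to-allylic-alcohol homologation), the carbinol carbon keeping its configuration.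

**Step 7**
Reactants: 4 3-[4-(benzyloxy)-3-methoxyphenyl]propanal oxime; 11 (2S)-1-[4-(benzyloxy)-3,5-dimethoxyphenyl]but-3-en-2-ol
Product: 14 (1S)-1-[(5S)-3-{2-[4-(benzyloxy)-3-methoxyphenyl]ethyl}-4,5-dihydro-1,2-oxazol-5-yl]-2-[4-(benzyloxy)-3,5-dimethoxyphenyl]ethan-1-ol, via hydroximoyl chloride 12 (not isolated), via nitrile oxide 13 (not isolated)
Conditions: 4 (1.3 equiv), t-BuOCl, CH2Cl2, −78 °C; the solution is added slowly to 11, i-PrOH (3.3 equiv), EtMgBr (3.0 equiv), CH2Cl2, 0 °C to rt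
Reagents that add atoms: none
Why: The magnesium alkoxides dehydrochlorinate 12 to nitrile oxide 13, whose oxygen binds the magnesium held by the C6 alkoxide of 11, so a concerted suprafacial (3+2) dipolar cycloaddition inside this chelate should form the C3–C4 bond at the terminal CH2 together with the O–C5 bond. The closest known reaction type is the hydroxyl-directed, syn-selective and rate-accelerated nitrile oxide cycloaddition to magnesium alkoxides of α-chiral terminal allylic alcohols. The 4,5-dihydro-1,2-oxazole ring closes by intermolecular (3+2) cycloaddition, both ring bonds arising in the same event. The new C5 stereocenter is controlled by the (S)-C6 carbinol: in the chelated transition state the O–Mg bond lies outside, the arylmethyl group anti to the incoming dipole and the hydrogen inside, which should deliver the syn (5S,1S) adduct. The step needs regioselectivity (oxygen to the internal alkene carbon), secured by the monosubstituted alkene and the chelate; facial selectivity, secured by the chelate; and a cycloaddition faster than dimerisation of 13 to the furoxan, secured by the alkoxide acceleration and slow addition of 12.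

**Step 8**
Reactants: 14 (1S)-1-[(5S)-3-{2-[4-(benzyloxy)-3-methoxyphenyl]ethyl}-4,5-dihydro-1,2-oxazol-5-yl]-2-[4-(benzyloxy)-3,5-dimethoxyphenyl]ethan-1-ol
Product: 15 O-{(1S)-1-[(5S)-3-{2-[4-(benzyloxy)-3-methoxyphenyl]ethyl}-4,5-dihydro-1,2-oxazol-5-yl]-2-[4-(benzyloxy)-3,5-dimethoxyphenyl]ethyl} 1H-imidazole-1-carbothioate
Conditions: 1,1'-thiocarbonyldiimidazole, DMAP (cat.), THF, reflux
Reagents that add atoms: 1,1'-thiocarbonyldiimidazole, S=C(n1ccnc1)n1ccnc1
Why: Thioacyl transfer to the only free hydroxyl gives the radical-labile thiocarbamate (first half of a Barton–McCombie deoxygenation) under neutral conditions that do not deprotonate C4 of the heterocycle.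

**Step 9**
Reactants: 15 O-{(1S)-1-[(5S)-3-{2-[4-(benzyloxy)-3-methoxyphenyl]ethyl}-4,5-dihydro-1,2-oxazol-5-yl]-2-[4-(benzyloxy)-3,5-dimethoxyphenyl]ethyl} 1H-imidazole-1-carbothioate
Product: 16 (5R)-3-{2-[4-(benzyloxy)-3-methoxyphenyl]ethyl}-5-{2-[4-(benzyloxy)-3,5-dimethoxyphenyl]ethyl}-4,5-dihydro-1,2-oxazole
Conditions: Bu3SnH (2 equiv, kept in excess), AIBN (cat.), toluene, 100 °C
Reagents that add atoms: none
Why: Barton–McCombie deoxygenation: the stannyl radical adds to C=S, fragmentation gives the secondary C6 radical, and this should take hydrogen from the excess Bu3SnH before it can open the neighbouring O–C5 bond; C5 is untouched and its descriptor changes from S to R only through the CIP ranking.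

**Step 10**
Reactants: 16 (5R)-3-{2-[4-(benzyloxy)-3-methoxyphenyl]ethyl}-5-{2-[4-(benzyloxy)-3,5-dimethoxyphenyl]ethyl}-4,5-dihydro-1,2-oxazole
Product: 17 (5R)-1-[4-(benzyloxy)-3-methoxyphenyl]-7-[4-(benzyloxy)-3,5-dimethoxyphenyl]-5-hydroxyheptan-3-one
Conditions: H2 (1 atm), Raney Ni, B(OH)3, MeOH/H2O (5:1), rt
Reagents that add atoms: water, O
Why: Hydrogenolysis of the weak N–O bond gives the β-hydroxy imine, which the boric acid buffer should hydrolyse to the ketone faster than it is reduced (isoxazoline-to-aldol unmasking); C5 is not involved and is retained.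

**Step 11**
Reactants: 17 (5R)-1-[4-(benzyloxy)-3-methoxyphenyl]-7-[4-(benzyloxy)-3,5-dimethoxyphenyl]-5-hydroxyheptan-3-one
Product: 18 (5R)-5-hydroxy-7-(4-hydroxy-3,5-dimethoxyphenyl)-1-(4-hydroxy-3-methoxyphenyl)heptan-3-one
Conditions: H2 (1 atm), Pd/C, EtOAc, rt
Reagents that add atoms: none
Why: Neutral hydrogenolysis of both aryl benzyl ethers frees the phenols without acid or base, so the β-hydroxy ketone should neither dehydrate nor undergo retro-aldol cleavage and C5 stays R.

**Compound list**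
1 | methyl 3-(4-hydroxy-3-methoxyphenyl)propanoate | COC(=O)CCc1ccc(O)c(OC)c1 | starting material
2 | methyl 3-[4-(benzyloxy)-3-methoxyphenyl]propanoate | COC(=O)CCc1ccc(OCc2ccccc2)c(OC)c1 | intermediate
3 | 3-[4-(benzyloxy)-3-methoxyphenyl]propanal | O=CCCc1ccc(OCc2ccccc2)c(OC)c1 | intermediate
4 | 3-[4-(benzyloxy)-3-methoxyphenyl]propanal oxime (E/Z mixture) | ON=CCCc1ccc(OCc2ccccc2)c(OC)c1 | intermediate
5 | 4-bromo-2,6-dimethoxyphenol | COc1cc(Br)cc(OC)c1O | starting material
6 | 2-(benzyloxy)-5-bromo-1,3-dimethoxybenzene | COc1cc(Br)cc(OC)c1OCc1ccccc1 | intermediate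
7 | (2S)-2-(chloromethyl)oxirane, (S)-epichlorohydrin | ClC[C@@H]1CO1 | starting material
8 | [4-(benzyloxy)-3,5-dimethoxyphenyl]magnesium bromide | COc1cc([Mg]Br)cc(OC)c1OCc1ccccc1 | intermediate
9 | (2S)-1-[4-(benzyloxy)-3,5-dimethoxyphenyl]-3-chloropropan-2-ol | ClC[C@@H](O)Cc1cc(OC)c(OCc2ccccc2)c(OC)c1 | intermediate
10 | (2S)-2-{[4-(benzyloxy)-3,5-dimethoxyphenyl]methyl}oxirane | C1[C@@H](O1)Cc1cc(OC)c(OCc2ccccc2)c(OC)c1 | intermediate
11 | (2S)-1-[4-(benzyloxy)-3,5-dimethoxyphenyl]but-3-en-2-ol | C=C[C@@H](O)Cc1cc(OC)c(OCc2ccccc2)c(OC)c1 | intermediate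
12 | 3-[4-(benzyloxy)-3-methoxyphenyl]-N-hydroxypropanimidoyl chloride | ON=C(Cl)CCc1ccc(OCc2ccccc2)c(OC)c1 | intermediate
13 | 3-[4-(benzyloxy)-3-methoxyphenyl]propanenitrile oxide | [O-][N+]#CCCc1ccc(OCc2ccccc2)c(OC)c1 | intermediate
14 | (1S)-1-[(5S)-3-{2-[4-(benzyloxy)-3-methoxyphenyl]ethyl}-4,5-dihydro-1,2-oxazol-5-yl]-2-[4-(benzyloxy)-3,5-dimethoxyphenyl]ethan-1-ol | COc1cc(CCC2=NO[C@@H](C2)[C@@H](O)Cc2cc(OC)c(OCc3ccccc3)c(OC)c2)ccc1OCc1ccccc1 | intermediate
15 | O-{(1S)-1-[(5S)-3-{2-[4-(benzyloxy)-3-methoxyphenyl]ethyl}-4,5-dihydro-1,2-oxazol-5-yl]-2-[4-(benzyloxy)-3,5-dimethoxyphenyl]ethyl} 1H-imidazole-1-carbothioate | COc1cc(CCC2=NO[C@@H](C2)[C@@H](OC(=S)n2ccnc2)Cc2cc(OC)c(OCc3ccccc3)c(OC)c2)ccc1OCc1ccccc1 | intermediate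
16 | (5R)-3-{2-[4-(benzyloxy)-3-methoxyphenyl]ethyl}-5-{2-[4-(benzyloxy)-3,5-dimethoxyphenyl]ethyl}-4,5-dihydro-1,2-oxazole | COc1cc(CCC2=NO[C@@H](C2)CCc2cc(OC)c(OCc3ccccc3)c(OC)c2)ccc1OCc1ccccc1 | intermediate
17 | (5R)-1-[4-(benzyloxy)-3-methoxyphenyl]-7-[4-(benzyloxy)-3,5-dimethoxyphenyl]-5-hydroxyheptan-3-one | COc1cc(CCC(=O)C[C@H](O)CCc2cc(OC)c(OCc3ccccc3)c(OC)c2)ccc1OCc1ccccc1 | intermediate
18 | (5R)-5-hydroxy-7-(4-hydroxy-3,5-dimethoxyphenyl)-1-(4-hydroxy-3-methoxyphenyl)heptan-3-one | COc1cc(CCC(=O)C[C@H](O)CCc2cc(OC)c(O)c(OC)c2)ccc1O | target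

**Step count and risks**
Total steps: 11. Longest linear sequence: 8 steps (steps 4 to 11, from compound 5).

Steps most likely to fail:

1. Step 7. The nitrile oxide may dimerise to the furoxan faster than it is captured, or the chelate may not be maintained, which would erode the facial selectivity at C5. Fallback (acyl-anion opening of an epoxide in place of the cycloaddition; sets out from 3 and 8, returns at 17): aldehyde 3 with propane-1,3-dithiol and BF3·OEt2 should give 2-{2-[4-(benzyloxy)-3-methoxyphenyl]ethyl}-1,3-dithiane F1. Arylmagnesium bromide 8 coupled with 4-bromobut-1-ene (Li2CuCl4 cat., THF) should give 2-(benzyloxy)-5-(but-3-en-1-yl)-1,3-dimethoxybenzene F2. Epoxidation (mCPBA, NaHCO3, CH2Cl2) gives racemic 2-{2-[4-(benzyloxy)-3,5-dimethoxyphenyl]ethyl}oxirane F3. Hydrolytic kinetic resolution with the enantiomer of the chiral (salen)Co(OAc) complex of trivalent cobalt that consumes the (S)-epoxide leaves (2R)-2-{2-[4-(benzyloxy)-3,5-dimethoxyphenyl]ethyl}oxirane F4. Lithiated F1 (t-BuLi, THF/HMPA, −78 °C) opens F4 at its terminal carbon, forming the same C3–C4 bond, to give (2R)-1-(2-{2-[4-(benzyloxy)-3-methoxyphenyl]ethyl}-1,3-dithian-2-yl)-4-[4-(benzyloxy)-3,5-dimethoxyphenyl]butan-2-ol F5. Hg(ClO4)2/CaCO3 in aqueous THF unmasks the ketone to give 17, which continues with step 11.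

2. Step 9. The C6 radical may fragment with opening of the O–C5 bond (loss of the ring and of the C5 stereocenter), or the chain may propagate poorly. Fallback (ionic elimination and alkene reduction in place of the radical deoxygenation; sets out from 14, returns at 16): MsCl/Et3N should give (1S)-1-[(5S)-3-{2-[4-(benzyloxy)-3-methoxyphenyl]ethyl}-4,5-dihydro-1,2-oxazol-5-yl]-2-[4-(benzyloxy)-3,5-dimethoxyphenyl]ethyl methanesulfonate F6. DBU in toluene at 80 °C should eliminate toward the benzylic C7–H to give (5S)-3-{2-[4-(benzyloxy)-3-methoxyphenyl]ethyl}-5-{(E)-2-[4-(benzyloxy)-3,5-dimethoxyphenyl]ethenyl}-4,5-dihydro-1,2-oxazole F7. Diimide (2-nitrobenzenesulfonohydrazide, Et3N) should then saturate the C6=C7 bond without touching N–O or C=N, giving 16.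

3. Step 6. The ylide may decompose before the epoxide formed in the flask is homologated, or the base may isomerise the benzylic epoxide to the cinnamyl alcohol. Fallback (selenium-based homologation; sets out from 9, returns at 11): 9 is closed with aqueous NaOH and epoxide 10 is now isolated. PhSeCH2Li (from bis(phenylselanyl)methane and n-BuLi, THF, −78 °C) opens 10 at the terminal carbon to give (2S)-1-[4-(benzyloxy)-3,5-dimethoxyphenyl]-4-(phenylselanyl)butan-2-ol F8. Oxidation (H2O2, pyridine, CH2Cl2) and selenoxide syn-elimination at rt should give 11.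

**Further compounds**
F1 | step 7 | 2-{2-[4-(benzyloxy)-3-methoxyphenyl]ethyl}-1,3-dithiane | COc1cc(CCC2SCCCS2)ccc1OCc1ccccc1
F2 | step 7 | 2-(benzyloxy)-5-(but-3-en-1-yl)-1,3-dimethoxybenzene | C=CCCc1cc(OC)c(OCc2ccccc2)c(OC)c1
F3 | step 7 | racemic 2-{2-[4-(benzyloxy)-3,5-dimethoxyphenyl]ethyl}oxirane | C1OC1CCc1cc(OC)c(OCc2ccccc2)c(OC)c1
F4 | step 7 | (2R)-2-{2-[4-(benzyloxy)-3,5-dimethoxyphenyl]ethyl}oxirane | C1[C@H](O1)CCc1cc(OC)c(OCc2ccccc2)c(OC)c1
F5 | step 7 | (2R)-1-(2-{2-[4-(benzyloxy)-3-methoxyphenyl]ethyl}-1,3-dithian-2-yl)-4-[4-(benzyloxy)-3,5-dimethoxyphenyl]butan-2-ol | COc1cc(CCC2(C[C@H](O)CCc3cc(OC)c(OCc4ccccc4)c(OC)c3)SCCCS2)ccc1OCc1ccccc1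
F6 | step 9 | (1S)-1-[(5S)-3-{2-[4-(benzyloxy)-3-methoxyphenyl]ethyl}-4,5-dihydro-1,2-oxazol-5-yl]-2-[4-(benzyloxy)-3,5-dimethoxyphenyl]ethyl methanesulfonate | COc1cc(CCC2=NO[C@@H](C2)[C@@H](OS(C)(=O)=O)Cc2cc(OC)c(OCc3ccccc3)c(OC)c2)ccc1OCc1ccccc1
F7 | step 9 | (5S)-3-{2-[4-(benzyloxy)-3-methoxyphenyl]ethyl}-5-{(E)-2-[4-(benzyloxy)-3,5-dimethoxyphenyl]ethenyl}-4,5-dihydro-1,2-oxazole | COc1cc(CCC2=NO[C@@H](C2)/C=C/c2cc(OC)c(OCc3ccccc3)c(OC)c2)ccc1OCc1ccccc1
F8 | step 6 | (2S)-1-[4-(benzyloxy)-3,5-dimethoxyphenyl]-4-(phenylselanyl)butan-2-ol | c1ccccc1[Se]CC[C@@H](O)Cc1cc(OC)c(OCc2ccccc2)c(OC)c1
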